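## Retrosynthetic overview

1. The C3 acetate and C8 angelate go on last, onto the finished bicyclic alcohol (27 ⇐ 26 ⇐ 25 ⇐ 23).
2. Key step: the C7–C8 bond is made by an intramolecular CrCl2-mediated (Nozaki–Hiyama–Kishi/Barbier) allylation of the C8 aldehyde by the 3-(bromomethyl)butenolide in 21. This closes the ten-membered ring, sets C7 and C8 and delivers the α-methylene lactone in one operation. The usual plan (intermolecular Barbier, then ring-closing metathesis at C1=C2) is deliberately not used.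
3. The butenolide comes from the C6 propargylic alcohol 14 by hydroalumination/iodination and carbonylative lactonisation; C6 is set by asymmetric alkynylation of Z-enal 12.
4. The 4Z olefin comes from syn-carbocupration of ynoate 9; C3 is set by asymmetric alkynylation of E-enal 6.
5. C10 (with C8, C9 and C1) comes from (R)-citramalic acid 1. Ring order: five-membered butenolide first, ten-membered carbocycle second.

## Assumptions

- Atom labels C1–C13 follow germacranolide numbering: lactone C12(=O)–O–C6, C11=C13H2, carbocycle C1–C10 with C3–OAc, C4–CH3, C8–O-angeloyl, C10(CH3)OH.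
- (R,R)-ProPhenol is taken as the ligand hand that sends the alkynylzinc to the Re face of an enal; if the first run shows the opposite sense, (S,S)-ProPhenol is used in steps 4 and 9 and nothing else changes.
- Metal alkoxides that are only protonated at work-up are not numbered; intermediates that undergo a further bond-forming event in the same flask are.

## Route

Step 1
Reactants: 1 (R)-citramalic acid
Product: 2 dimethyl (2R)-2-hydroxy-2-methylbutanedioate
Conditions: HCl (1.25 M in MeOH), rt, 24 h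
Reagents that add atoms: methanol, CO
Why: Fischer esterification at room temperature converts both carboxyl groups without dehydrating the tertiary carbinol, so the future C10 stays R.

Step 2
Reactants: 2 dimethyl (2R)-2-hydroxy-2-methylbutanedioate
Product: 3 methyl (3R)-3,4-dihydroxy-3-methylbutanoate
Conditions: BH3·SMe2 (1.05 equiv), NaBH4 (5 mol %), THF, 0 °C → rt; MeOH quench; used at once
Reagents that add atoms: none
Why: Hydroxyl-directed borane reduction of an α-hydroxy ester: the O-bound borane delivers hydride through a five-membered chelate only to the ester on the carbinol carbon, leaving the CH2CO2Me ester (future C8) and the stereocentre untouched.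

Step 3
Reactants: 3 methyl (3R)-3,4-dihydroxy-3-methylbutanoate; 4 (triphenylphosphoranylidene)acetaldehyde
Product: 6 methyl (3R,4E)-3-hydroxy-3-methyl-6-oxohex-4-enoate, via hydroxy aldehyde 5 (not isolated)
Conditions: Dess–Martin periodinane, pyridine, CH2Cl2, 0 °C; then 4 (1.2 equiv), rt → 40 °C
Reagents that add atoms: (triphenylphosphoranylidene)acetaldehyde (4), O=CC=P(c1ccccc1)(c1ccccc1)c1ccccc1
Why: One-pot Dess–Martin oxidation/Wittig olefination: only the primary alcohol can be oxidised, and the sensitive α-hydroxy aldehyde is trapped at once by the stabilised ylide, which gives the E-enal (C1=C2) selectively.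

Step 4
Reactants: 6 methyl (3R,4E)-3-hydroxy-3-methyl-6-oxohex-4-enoate; 7 methyl propiolate
Product: 8 dimethyl (4S,5E,7R)-4,7-dihydroxy-7-methylnon-5-en-2-ynedioate
Conditions: 7 (3 equiv), Me2Zn (4 equiv), (R,R)-ProPhenol (20 mol %), Ph3PO (40 mol %), toluene, 4 °C, 48 h; aq. NH4Cl
Reagents that add atoms: methyl propiolate (7), C#CC(=O)OC
Why: Zinc–ProPhenol-catalysed enantioselective alkynylation (1,2-addition of a zinc acetylide to an enal) delivers the alkynyl group to the Re face of the C3 aldehyde inside the chiral dinuclear zinc pocket and sets 3S, the tertiary OH being carried as its zinc alkoxide by the extra Me2Zn.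

Step 5
Reactants: 8 dimethyl (4S,5E,7R)-4,7-dihydroxy-7-methylnon-5-en-2-ynedioate
Product: 9 dimethyl (4S,5E,7R)-7-methyl-4,7-bis(triethylsilyloxy)non-5-en-2-ynedioate
Conditions: TESOTf (2.5 equiv), 2,6-lutidine, CH2Cl2, −78 → 0 °C
Reagents that add atoms: triethylsilyl trifluoromethanesulfonate, CC[Si](CC)(CC)OS(=O)(=O)C(F)(F)F
Why: Silyl triflate silylation caps the secondary propargylic and the tertiary alcohol together with groups that survive cuprate, hydride and chromium chemistry and come off together with fluoride at the end.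

Step 6
Reactants: 9 dimethyl (4S,5E,7R)-7-methyl-4,7-bis(triethylsilyloxy)non-5-en-2-ynedioate
Product: 10 dimethyl (2Z,4S,5E,7R)-3,7-dimethyl-4,7-bis(triethylsilyloxy)nona-2,5-dienedioate
Conditions: Me2CuLi (from CuBr·SMe2 and MeLi, 2 equiv), THF, −78 °C, 30 min; MeOH then aq. NH4Cl at −78 °C
Reagents that add atoms: lithium dimethylcuprate Me2CuLi, [Li+].C[Cu-]C
Why: Syn-carbocupration (conjugate addition of a Gilman cuprate to a γ-silyloxy ynoate) puts CH3 on C4 and copper on C5 on the same side, and protonation at −78 °C before the vinylcuprate equilibrates gives the Z-enoate with C3 and C6 cis, which is the 4Z geometry of the target, while the saturated ester is inert.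

Step 7
Reactants: 10 dimethyl (2Z,4S,5E,7R)-3,7-dimethyl-4,7-bis(triethylsilyloxy)nona-2,5-dienedioate
Product: 11 (2Z,4S,5E,7R)-3,7-dimethyl-4,7-bis(triethylsilyloxy)nona-2,5-diene-1,9-diol
Conditions: i-Bu2AlH (6 equiv), CH2Cl2, −78 → −20 °C; aq. potassium sodium tartrate
Reagents that add atoms: none
Why: Hydride 1,2-reduction with i-Bu2AlH takes both esters to primary alcohols in one operation without touching the silyl ethers or the olefin geometries.

Step 8
Reactants: 11 (2Z,4S,5E,7R)-3,7-dimethyl-4,7-bis(triethylsilyloxy)nona-2,5-diene-1,9-diol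
Product: 12 (2Z,4S,5E,7R)-9-hydroxy-3,7-dimethyl-4,7-bis(triethylsilyloxy)nona-2,5-dienal
Conditions: MnO2 (activated, 20 equiv), CH2Cl2, rt, dark
Reagents that add atoms: none
Why: Chemoselective allylic oxidation with MnO2 converts only the allylic C6 alcohol to the enal under neutral conditions that keep the Z geometry, leaving the saturated C8 alcohol free.

Step 9
Reactants: 12 (2Z,4S,5E,7R)-9-hydroxy-3,7-dimethyl-4,7-bis(triethylsilyloxy)nona-2,5-dienal; 13 4-methoxybenzyl propargyl ether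
Product: 14 (4S,5Z,7S,8E,10R)-1-(4-methoxybenzyloxy)-6,10-dimethyl-7,10-bis(triethylsilyloxy)dodeca-5,8-dien-2-yne-4,12-diol
Conditions: 13 (3 equiv), Me2Zn (4.5 equiv), (R,R)-ProPhenol (20 mol %), Ph3PO (40 mol %), toluene, 4 °C → rt; aq. NH4Cl
Reagents that add atoms: 4-methoxybenzyl propargyl ether (13), COc1ccc(COCC#C)cc1
Why: A second zinc–ProPhenol alkynylation adds the alkynylzinc to the Re face of the C6 aldehyde under catalyst control (the C3 centre is 1,4-remote) and sets 6S, the primary OH being masked in situ as its zinc alkoxide.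

Step 10
Reactants: 14 (4S,5Z,7S,8E,10R)-1-(4-methoxybenzyloxy)-6,10-dimethyl-7,10-bis(triethylsilyloxy)dodeca-5,8-dien-2-yne-4,12-diol
Product: 16 (2Z,4S,5Z,7S,8E,10R)-2-iodo-1-(4-methoxybenzyloxy)-6,10-dimethyl-7,10-bis(triethylsilyloxy)dodeca-2,5,8-triene-4,12-diol, via vinylalanate 15 (not isolated)
Conditions: NaAlH2(OCH2CH2OMe)2 (Red-Al, 3.5 equiv), THF, 0 °C, 2 h; then I2, THF, −78 °C; aq. Na2S2O3
Reagents that add atoms: iodine, II
Why: Hydroxyl-directed trans-hydroalumination of a propargylic alcohol delivers hydride to C7 and aluminium to C11 within a five-membered alkoxyaluminate, and iodine cleaves the C–Al bond with retention so that iodine ends up cis to the C6 carbinol as lactonisation requires, the temperature being kept at or below 0 °C to suppress β-elimination of the benzyloxy group to an allene.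

Step 11
Reactants: 16 (2Z,4S,5Z,7S,8E,10R)-2-iodo-1-(4-methoxybenzyloxy)-6,10-dimethyl-7,10-bis(triethylsilyloxy)dodeca-2,5,8-triene-4,12-diol
Product: 17 (5S)-5-[(1Z,3S,4E,6R)-8-hydroxy-2,6-dimethyl-3,6-bis(triethylsilyloxy)octa-1,4-dien-1-yl]-3-[(4-methoxybenzyloxy)methyl]furan-2(5H)-one
Conditions: Pd(PPh3)4 (5 mol %), CO (1 atm), i-Pr2NEt (1.5 equiv), THF/MeCN, rt
Reagents that add atoms: carbon monoxide, [C-]#[O+]
Why: Palladium-catalysed carbonylative lactonisation: oxidative addition of the vinyl iodide to zerovalent palladium, CO insertion and capture of the acylpalladium by the cis C6 hydroxyl close the butenolide (the first ring) without involving the C6 stereocentre.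

Step 12
Reactants: 17 (5S)-5-[(1Z,3S,4E,6R)-8-hydroxy-2,6-dimethyl-3,6-bis(triethylsilyloxy)octa-1,4-dien-1-yl]-3-[(4-methoxybenzyloxy)methyl]furan-2(5H)-one
Product: 18 (3R,4E,6S,7Z)-8-[(2S)-4-[(4-methoxybenzyloxy)methyl]-5-oxo-2,5-dihydrofuran-2-yl]-3,7-dimethyl-3,6-bis(triethylsilyloxy)octa-4,7-dienal
Conditions: Dess–Martin periodinane, pyridine, CH2Cl2, 0 °C → rt
Reagents that add atoms: none
Why: Dess–Martin oxidation of the only free alcohol gives the C8 aldehyde under buffered, non-basic conditions that neither enolise the butenolide nor eliminate the β-silyloxy group.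

Step 13
Reactants: 18 (3R,4E,6S,7Z)-8-[(2S)-4-[(4-methoxybenzyloxy)methyl]-5-oxo-2,5-dihydrofuran-2-yl]-3,7-dimethyl-3,6-bis(triethylsilyloxy)octa-4,7-dienal
Product: 19 (3R,4E,6S,7Z)-8-[(2S)-4-(hydroxymethyl)-5-oxo-2,5-dihydrofuran-2-yl]-3,7-dimethyl-3,6-bis(triethylsilyloxy)octa-4,7-dienal
Conditions: DDQ (1.3 equiv), CH2Cl2/pH 7 buffer (10:1), 0 °C
Reagents that add atoms: none
Why: Oxidative cleavage of the 4-methoxybenzyl ether with DDQ (hydride abstraction from the electron-rich benzylic position, then hydrolysis) is faster than any reaction at the silyl ethers and leaves the aldehyde alone.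

Step 14
Reactants: 19 (3R,4E,6S,7Z)-8-[(2S)-4-(hydroxymethyl)-5-oxo-2,5-dihydrofuran-2-yl]-3,7-dimethyl-3,6-bis(triethylsilyloxy)octa-4,7-dienal
Product: 21 (3R,4E,6S,7Z)-8-[(2S)-4-(bromomethyl)-5-oxo-2,5-dihydrofuran-2-yl]-3,7-dimethyl-3,6-bis(triethylsilyloxy)octa-4,7-dienal, via allylic mesylate 20 (not isolated)
Conditions: MsCl, Et3N, THF, −40 °C, 15 min; then LiBr, THF, −40 → 0 °C; used at once
Reagents that add atoms: lithium bromide LiBr, [Li+].[Br-]
Why: Sulfonylation followed by SN2 (Finkelstein-type) displacement gives the primary allylic bromide at low temperature and without strong base, so the epimerisable C6 centre and the β-silyloxy aldehyde survive.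

Step 15
Reactants: 21 (3R,4E,6S,7Z)-8-[(2S)-4-(bromomethyl)-5-oxo-2,5-dihydrofuran-2-yl]-3,7-dimethyl-3,6-bis(triethylsilyloxy)octa-4,7-dienal
Product: 23 (3aS,4R,6R,7E,9S,10Z,11aS)-4-hydroxy-6,10-dimethyl-3-methylidene-6,9-bis(triethylsilyloxy)-3a,4,5,6,9,11a-hexahydrocyclodeca[b]furan-2(3H)-one, via allylchromium dichloride 22 (not isolated)
Conditions: CrCl2 (8 equiv), THF, rt, syringe-pump addition of 21 over 12 h (final 2 mM); aq. NH4Cl
Reagents that add atoms: none
Why: Intramolecular Nozaki–Hiyama–Kishi-type (Barbier) allylation: CrCl2 turns the bromide into an allylchromium species (trivalent chromium) that adds through its γ-carbon C7 to the tethered C8 aldehyde in a six-membered chair (Zimmerman–Traxler) transition state, attack anti to the C6 side chain giving the trans-fused lactone (7S), the ring-locked allyl geometry with the C9 chain equatorial giving 8R, and the exocyclic methylene lactone and the ten-membered ring appearing together.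

Step 16
Reactants: 23 (3aS,4R,6R,7E,9S,10Z,11aS)-4-hydroxy-6,10-dimethyl-3-methylidene-6,9-bis(triethylsilyloxy)-3a,4,5,6,9,11a-hexahydrocyclodeca[b]furan-2(3H)-one; 24 angelic acid
Product: 25 (3aS,4R,6R,7E,9S,10Z,11aS)-6,10-dimethyl-3-methylidene-2-oxo-6,9-bis(triethylsilyloxy)-2,3,3a,4,5,6,9,11a-octahydrocyclodeca[b]furan-4-yl (2Z)-2-methylbut-2-enoate
Conditions: 24, 2,4,6-trichlorobenzoyl chloride, Et3N, toluene, rt, 2 h; then 23, toluene, 75 °C
Reagents that add atoms: angelic acid (24), C/C=C(/C)C(=O)O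
Why: Yamaguchi-type mixed-anhydride esterification without a nucleophilic catalyst acylates the only free (secondary C8) alcohol at its less hindered angeloyl carbonyl and avoids the addition–elimination pathway that would isomerise the Z (angelate) double bond to the tiglate.

Step 17
Reactants: 25 (3aS,4R,6R,7E,9S,10Z,11aS)-6,10-dimethyl-3-methylidene-2-oxo-6,9-bis(triethylsilyloxy)-2,3,3a,4,5,6,9,11a-octahydrocyclodeca[b]furan-4-yl (2Z)-2-methylbut-2-enoate
Product: 26 (3aS,4R,6R,7E,9S,10Z,11aS)-6,9-dihydroxy-6,10-dimethyl-3-methylidene-2-oxo-2,3,3a,4,5,6,9,11a-octahydrocyclodeca[b]furan-4-yl (2Z)-2-methylbut-2-enoate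
Conditions: HF·pyridine, pyridine, THF, 0 °C → rt
Reagents that add atoms: none
Why: Buffered fluoride-mediated desilylation removes both triethylsilyl ethers under conditions tolerated by the α-methylene lactone, the angelate and the doubly allylic C3 carbinol.

Step 18
Reactants: 26 (3aS,4R,6R,7E,9S,10Z,11aS)-6,9-dihydroxy-6,10-dimethyl-3-methylidene-2-oxo-2,3,3a,4,5,6,9,11a-octahydrocyclodeca[b]furan-4-yl (2Z)-2-methylbut-2-enoate
Product: 27 CNP0181631.2, (3aS,4R,6R,7E,9S,10Z,11aS)-9-acetoxy-6-hydroxy-6,10-dimethyl-3-methylidene-2-oxo-2,3,3a,4,5,6,9,11a-octahydrocyclodeca[b]furan-4-yl (2Z)-2-methylbut-2-enoate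
Conditions: Ac2O (1.5 equiv), pyridine, DMAP (5 mol %), CH2Cl2, 0 °C
Reagents that add atoms: acetic anhydride, CC(=O)OC(C)=O
Why: Nucleophile-catalysed acetylation is selective for the secondary C3 alcohol because the tertiary C10 alcohol does not react at 0 °C, which completes the target with all five stereocentres and both ring olefins unchanged.

## Compound list

1 | (R)-citramalic acid, (2R)-2-hydroxy-2-methylbutanedioic acid | OC(=O)[C@](C)(O)CC(=O)O | starting material
2 | dimethyl (2R)-2-hydroxy-2-methylbutanedioate | COC(=O)[C@](C)(O)CC(=O)OC | intermediate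
3 | methyl (3R)-3,4-dihydroxy-3-methylbutanoate | OC[C@](C)(O)CC(=O)OC | intermediate
4 | (triphenylphosphoranylidene)acetaldehyde | O=CC=P(c1ccccc1)(c1ccccc1)c1ccccc1 | starting material
5 | methyl (3R)-3-hydroxy-3-methyl-4-oxobutanoate (not isolated) | O=C[C@](C)(O)CC(=O)OC | intermediate
6 | methyl (3R,4E)-3-hydroxy-3-methyl-6-oxohex-4-enoate | O=C/C=C/[C@](C)(O)CC(=O)OC | intermediate
7 | methyl propiolate | C#CC(=O)OC | starting material
8 | dimethyl (4S,5E,7R)-4,7-dihydroxy-7-methylnon-5-en-2-ynedioate | COC(=O)C#C[C@@H](O)/C=C/[C@](C)(O)CC(=O)OC | intermediate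
9 | dimethyl (4S,5E,7R)-7-methyl-4,7-bis(triethylsilyloxy)non-5-en-2-ynedioate | COC(=O)C#C[C@@H](O[Si](CC)(CC)CC)/C=C/[C@](C)(O[Si](CC)(CC)CC)CC(=O)OC | intermediate
10 | dimethyl (2Z,4S,5E,7R)-3,7-dimethyl-4,7-bis(triethylsilyloxy)nona-2,5-dienedioate | COC(=O)/C=C(/C)[C@@H](O[Si](CC)(CC)CC)/C=C/[C@](C)(O[Si](CC)(CC)CC)CC(=O)OC | intermediate
11 | (2Z,4S,5E,7R)-3,7-dimethyl-4,7-bis(triethylsilyloxy)nona-2,5-diene-1,9-diol | OC/C=C(/C)[C@@H](O[Si](CC)(CC)CC)/C=C/[C@](C)(O[Si](CC)(CC)CC)CCO | intermediate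
12 | (2Z,4S,5E,7R)-9-hydroxy-3,7-dimethyl-4,7-bis(triethylsilyloxy)nona-2,5-dienal | O=C/C=C(/C)[C@@H](O[Si](CC)(CC)CC)/C=C/[C@](C)(O[Si](CC)(CC)CC)CCO | intermediate
13 | 4-methoxybenzyl propargyl ether, 1-methoxy-4-[(prop-2-yn-1-yloxy)methyl]benzene | COc1ccc(COCC#C)cc1 | starting material
14 | (4S,5Z,7S,8E,10R)-1-(4-methoxybenzyloxy)-6,10-dimethyl-7,10-bis(triethylsilyloxy)dodeca-5,8-dien-2-yne-4,12-diol | COc1ccc(COCC#C[C@@H](O)/C=C(/C)[C@@H](O[Si](CC)(CC)CC)/C=C/[C@](C)(O[Si](CC)(CC)CC)CCO)cc1 | intermediate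
15 | sodium (5S)-2,2-bis(2-methoxyethoxy)-3-[(4-methoxybenzyloxy)methyl]-5-[(1Z,3S,4E,6R)-8-hydroxy-2,6-dimethyl-3,6-bis(triethylsilyloxy)octa-1,4-dien-1-yl]-2,5-dihydro-1,2-oxaluminol-2-uide (cyclic alkoxy(vinyl)aluminate, not isolated; remote primary OH drawn free, aluminium-bound in the flask) | [Na+].COCCO[Al-]1(OCCOC)O[C@H](C=C1COCc1ccc(OC)cc1)/C=C(/C)[C@@H](O[Si](CC)(CC)CC)/C=C/[C@](C)(O[Si](CC)(CC)CC)CCO | intermediate
16 | (2Z,4S,5Z,7S,8E,10R)-2-iodo-1-(4-methoxybenzyloxy)-6,10-dimethyl-7,10-bis(triethylsilyloxy)dodeca-2,5,8-triene-4,12-diol | COc1ccc(COC/C(I)=C/[C@@H](O)/C=C(/C)[C@@H](O[Si](CC)(CC)CC)/C=C/[C@](C)(O[Si](CC)(CC)CC)CCO)cc1 | intermediate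
17 | (5S)-5-[(1Z,3S,4E,6R)-8-hydroxy-2,6-dimethyl-3,6-bis(triethylsilyloxy)octa-1,4-dien-1-yl]-3-[(4-methoxybenzyloxy)methyl]furan-2(5H)-one | COc1ccc(COCC2=C[C@@H](OC2=O)/C=C(/C)[C@@H](O[Si](CC)(CC)CC)/C=C/[C@](C)(O[Si](CC)(CC)CC)CCO)cc1 | intermediate
18 | (3R,4E,6S,7Z)-8-[(2S)-4-[(4-methoxybenzyloxy)methyl]-5-oxo-2,5-dihydrofuran-2-yl]-3,7-dimethyl-3,6-bis(triethylsilyloxy)octa-4,7-dienal | COc1ccc(COCC2=C[C@@H](OC2=O)/C=C(/C)[C@@H](O[Si](CC)(CC)CC)/C=C/[C@](C)(O[Si](CC)(CC)CC)CC=O)cc1 | intermediate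
19 | (3R,4E,6S,7Z)-8-[(2S)-4-(hydroxymethyl)-5-oxo-2,5-dihydrofuran-2-yl]-3,7-dimethyl-3,6-bis(triethylsilyloxy)octa-4,7-dienal | OCC1=C[C@@H](OC1=O)/C=C(/C)[C@@H](O[Si](CC)(CC)CC)/C=C/[C@](C)(O[Si](CC)(CC)CC)CC=O | intermediate
20 | [(5S)-5-[(1Z,3S,4E,6R)-2,6-dimethyl-8-oxo-3,6-bis(triethylsilyloxy)octa-1,4-dien-1-yl]-2-oxo-2,5-dihydrofuran-3-yl]methyl methanesulfonate (not isolated) | CS(=O)(=O)OCC1=C[C@@H](OC1=O)/C=C(/C)[C@@H](O[Si](CC)(CC)CC)/C=C/[C@](C)(O[Si](CC)(CC)CC)CC=O | intermediate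
21 | (3R,4E,6S,7Z)-8-[(2S)-4-(bromomethyl)-5-oxo-2,5-dihydrofuran-2-yl]-3,7-dimethyl-3,6-bis(triethylsilyloxy)octa-4,7-dienal | BrCC1=C[C@@H](OC1=O)/C=C(/C)[C@@H](O[Si](CC)(CC)CC)/C=C/[C@](C)(O[Si](CC)(CC)CC)CC=O | intermediate
22 | {[(5S)-5-[(1Z,3S,4E,6R)-2,6-dimethyl-8-oxo-3,6-bis(triethylsilyloxy)octa-1,4-dien-1-yl]-2-oxo-2,5-dihydrofuran-3-yl]methyl}chromium dichloride (allyl–CrCl2, trivalent chromium, THF ligands omitted, not isolated) | Cl[Cr](Cl)CC1=C[C@@H](OC1=O)/C=C(/C)[C@@H](O[Si](CC)(CC)CC)/C=C/[C@](C)(O[Si](CC)(CC)CC)CC=O | intermediate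
23 | (3aS,4R,6R,7E,9S,10Z,11aS)-4-hydroxy-6,10-dimethyl-3-methylidene-6,9-bis(triethylsilyloxy)-3a,4,5,6,9,11a-hexahydrocyclodeca[b]furan-2(3H)-one | C=C1C(=O)O[C@H]2/C=C(/C)[C@@H](O[Si](CC)(CC)CC)/C=C/[C@](C)(O[Si](CC)(CC)CC)C[C@@H](O)[C@H]12 | intermediate
24 | angelic acid, (2Z)-2-methylbut-2-enoic acid | C/C=C(/C)C(=O)O | starting material
25 | (3aS,4R,6R,7E,9S,10Z,11aS)-6,10-dimethyl-3-methylidene-2-oxo-6,9-bis(triethylsilyloxy)-2,3,3a,4,5,6,9,11a-octahydrocyclodeca[b]furan-4-yl (2Z)-2-methylbut-2-enoate | C=C1C(=O)O[C@H]2/C=C(/C)[C@@H](O[Si](CC)(CC)CC)/C=C/[C@](C)(O[Si](CC)(CC)CC)C[C@@H](OC(=O)/C(C)=C\C)[C@H]12 | intermediate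
26 | (3aS,4R,6R,7E,9S,10Z,11aS)-6,9-dihydroxy-6,10-dimethyl-3-methylidene-2-oxo-2,3,3a,4,5,6,9,11a-octahydrocyclodeca[b]furan-4-yl (2Z)-2-methylbut-2-enoate | C=C1C(=O)O[C@H]2/C=C(/C)[C@@H](O)/C=C/[C@](C)(O)C[C@@H](OC(=O)/C(C)=C\C)[C@H]12 | intermediate
27 | CNP0181631.2, (3aS,4R,6R,7E,9S,10Z,11aS)-9-acetoxy-6-hydroxy-6,10-dimethyl-3-methylidene-2-oxo-2,3,3a,4,5,6,9,11a-octahydrocyclodeca[b]furan-4-yl (2Z)-2-methylbut-2-enoate | C=C1C(=O)O[C@H]2/C=C(/C)[C@@H](OC(C)=O)/C=C/[C@](C)(O)C[C@@H](OC(=O)/C(C)=C\C)[C@H]12 | target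

## Step count and risks

Total step count: 18. Longest linear sequence: 18 steps from 1 (4, 7, 13 and 24 are bought and enter directly).

The three steps most likely to fail:

**Step 15 (macrocyclic chromium allylation).** The ring closure competes with oligomerisation, and the tether rather than the intrinsic transition-state preference may decide the C7/C8 outcome. The fallback sets out from 21 and returns at 23. Pd2(dba)3-catalysed borylation of the allylic bromide with bis(pinacolato)diboron in toluene gives the pinacol allylboronate aldehyde F1. Kept at 2 mM in toluene at 60–80 °C (Sc(OTf)3 if needed), F1 closes by thermal allylboration through the same closed six-membered chair, with no reducing metal and a tighter boron-centred transition state. Aqueous work-up of the borate gives 23.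

**Step 10 (hydroalumination/iodination).** The vinylalanate can eliminate the neighbouring benzyloxy group to an allene, or the hydride can be delivered with poor regiocontrol. The fallback sets out from 14 and returns at 16. [Cp*Ru(MeCN)3]PF6-catalysed trans-hydrosilylation with BnMe2SiH in CH2Cl2 places silicon on C11, distal to the free C6 hydroxyl, and gives the (Z)-vinylsilane F2, which carries no anionic vinyl–metal bond that could eliminate. Iododesilylation with N-iodosuccinimide in (CF3)2CHOH proceeds with retention and gives 16.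

**Step 16 (angeloylation).** Heating with base can isomerise the angelate to the tiglate or let the C8 alkoxide translactonise onto C12. The fallback sets out from 23 and returns at 25. Carbodiimide esterification of 23 with 2-[bis(2,2,2-trifluoroethoxy)phosphoryl]propanoic acid at 0 °C gives the phosphonopropanoate ester F3. Still–Gennari olefination of F3 with acetaldehyde (KN(SiMe3)2, 18-crown-6, THF, −78 °C) builds the (Z)-2-methylbut-2-enoate in place and gives 25.

## Further compounds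

F1 | step 15 | (3R,4E,6S,7Z)-3,7-dimethyl-8-[(2S)-5-oxo-4-[(4,4,5,5-tetramethyl-1,3,2-dioxaborolan-2-yl)methyl]-2,5-dihydrofuran-2-yl]-3,6-bis(triethylsilyloxy)octa-4,7-dienal | CC1(C)OB(CC2=C[C@@H](OC2=O)/C=C(/C)[C@@H](O[Si](CC)(CC)CC)/C=C/[C@](C)(O[Si](CC)(CC)CC)CC=O)OC1(C)C
F2 | step 10 | (2Z,4S,5Z,7S,8E,10R)-2-[benzyl(dimethyl)silyl]-1-(4-methoxybenzyloxy)-6,10-dimethyl-7,10-bis(triethylsilyloxy)dodeca-2,5,8-triene-4,12-diol | COc1ccc(COC/C(=C/[C@@H](O)/C=C(/C)[C@@H](O[Si](CC)(CC)CC)/C=C/[C@](C)(O[Si](CC)(CC)CC)CCO)[Si](C)(C)Cc2ccccc2)cc1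
F3 | step 16 | (3aS,4R,6R,7E,9S,10Z,11aS)-6,10-dimethyl-3-methylidene-2-oxo-6,9-bis(triethylsilyloxy)-2,3,3a,4,5,6,9,11a-octahydrocyclodeca[b]furan-4-yl 2-[bis(2,2,2-trifluoroethoxy)phosphoryl]propanoate (both epimers at the phosphonate carbon) | C=C1C(=O)O[C@H]2/C=C(/C)[C@@H](O[Si](CC)(CC)CC)/C=C/[C@](C)(O[Si](CC)(CC)CC)C[C@@H](OC(=O)C(C)P(=O)(OCC(F)(F)F)OCC(F)(F)F)[C@H]12
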